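Assumption: atoms carry the acetogenin labels C1 (alkyne CH) to C15 (ethyl CH3); the SMILES is read as (3E,6S,7S,9S,10S,12S,13R), and this isomer is made.

## Retrosynthetic overview

1. Tetrahydrofuran ring (formed last): transannular bromoetherification of a (Z)-oxocene enynol, C6–OH onto C9 with bromine delivered to C10.
2. Side chain: copper-catalysed opening of a C5–C6 terminal epoxide by an (E)-enynyl Grignard reagent (C4–C5 bond); the iodoenyne is built from trimethylsilylacetylene in its own branch.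
3. Oxocene ring (formed first): ring-closing metathesis of a C7/C12 bis-allyl ether; C12–Br by inversion of the alcohol from a chelation-controlled allylation.
4. Central ether: copper-carbene O–H insertion joining a diepoxybutane-derived C5–C9 alcohol to methyl 2-diazobutanoate (C13–O bond, C13 set).

## Route

Step 1
Reactants: 1 (2S,2'S)-2,2'-bioxirane [(2S,3S)-1,2:3,4-diepoxybutane]
Product: 2 tert-butyl{(1R)-2-chloro-1-[(2S)-oxiran-2-yl]ethoxy}dimethylsilane
Conditions: t-BuMe2SiCl (1.0 equiv), n-Bu4NCl (5 mol %), CH2Cl2, 25 °C; 1 in excess (3 equiv, recovered)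
Reagents that add atoms: tert-butyl(chloro)dimethylsilane, CC(C)(C)[Si](C)(C)Cl
Why: Halide-catalysed insertion of the chlorosilane into one oxirane of the C2-symmetric diepoxide (chloride opens at the terminal CH2, the alkoxide is silylated); no stereocentre is touched, so C6 and C7 come from the chiral pool, and the excess of 1 limits double opening.

Step 2
Reactants: 2 tert-butyl{(1R)-2-chloro-1-[(2S)-oxiran-2-yl]ethoxy}dimethylsilane
Product: 3 (2R,3S)-2-{[tert-butyl(dimethyl)silyl]oxy}-1-chlorohex-5-en-3-ol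
Conditions: CH2=CHMgBr, CuI (10 mol %), THF, −40 → −20 °C; then H2O
Reagents that add atoms: vinylmagnesium bromide, C=C[Mg]Br
Why: Copper-catalysed Grignard opening of the remaining terminal epoxide at its CH2 carbon installs the C8–C9 allyl arm and leaves the C7 hydroxyl as the only free OH; the primary chloride and silyl ether are inert at this temperature.

Step 3
Reactants: 4 methyl 2-oxobutanoate
Product: 5 methyl 2-[2-(4-methylbenzenesulfonyl)hydrazinylidene]butanoate
Conditions: TsNHNH2, MeOH, 25 °C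
Reagents that add atoms: 4-methylbenzenesulfonohydrazide, Cc1ccc(cc1)S(=O)(=O)NN
Why: Condensation of the ketone carbonyl with the sulfonyl hydrazide gives the tosylhydrazone.

Step 4
Reactants: 5 methyl 2-[2-(4-methylbenzenesulfonyl)hydrazinylidene]butanoate
Product: 6 methyl 2-diazobutanoate
Conditions: DBU, CH2Cl2, 0 → 25 °C
Reagents that add atoms: none
Why: Bamford–Stevens-type elimination of sulfinate from the deprotonated hydrazone gives the ester-stabilised diazo compound.

Step 5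
Reactants: 3 (2R,3S)-2-{[tert-butyl(dimethyl)silyl]oxy}-1-chlorohex-5-en-3-ol; 6 methyl 2-diazobutanoate
Product: 7 methyl (2R)-2-{[(4S,5R)-5-{[tert-butyl(dimethyl)silyl]oxy}-6-chlorohex-1-en-4-yl]oxy}butanoate
Conditions: [Cu(MeCN)4]PF6 (5 mol %), (Sa,S,S)-7,7'-bis(4-phenyl-4,5-dihydrooxazol-2-yl)-1,1'-spirobiindane (6 mol %), Na[B(3,5-(CF3)2C6H3)4] (6 mol %), 4 Å MS, CH2Cl2, 25 °C, slow addition of 6 (1.5 equiv)
Reagents that add atoms: none
Why: Proposed new method: a monovalent-copper/chiral spiro-bisoxazoline carbene O–H insertion run as a 1:1 fragment coupling of a hindered, polyfunctional chiral secondary alcohol with an α-ethyl diazo ester; the copper carbene from 6 is attacked by the C7 hydroxyl to give a copper-bound oxonium ylide (copper enolate), and the ligand-controlled 1,2-proton shift forms the C13–O bond and sets C13 (R), the cationic catalyst with the non-coordinating borate counter-ion and slow addition of 6 favouring O–H insertion over the 1,2-hydride shift to methyl but-2-enoate and over cyclopropanation of the allyl group (the ligand antipode is taken if the first run shows the mismatched pairing with the resident C6/C7 centres); closest known reaction type: copper/spiro-bisoxazoline-catalysed enantioselective O–H insertion of α-diazopropionates into simple alcohols, phenols and water.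

Step 6
Reactants: 7 methyl (2R)-2-{[(4S,5R)-5-{[tert-butyl(dimethyl)silyl]oxy}-6-chlorohex-1-en-4-yl]oxy}butanoate
Product: 8 (2R)-2-{[(4S,5R)-5-{[tert-butyl(dimethyl)silyl]oxy}-6-chlorohex-1-en-4-yl]oxy}butanal
Conditions: i-Bu2AlH (1.1 equiv), CH2Cl2, −78 °C; then MeOH, aq. potassium sodium tartrate
Reagents that add atoms: none
Why: Half-reduction of the α-alkoxy methyl ester stops at the chelated tetrahedral aluminium alkoxide at −78 °C and releases the aldehyde on work-up without epimerising C13; the aldehyde is used at once.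

Step 7
Reactants: 8 (2R)-2-{[(4S,5R)-5-{[tert-butyl(dimethyl)silyl]oxy}-6-chlorohex-1-en-4-yl]oxy}butanal
Product: 9 (4R,5R)-5-{[(4S,5R)-5-{[tert-butyl(dimethyl)silyl]oxy}-6-chlorohex-1-en-4-yl]oxy}hept-1-en-4-ol
Conditions: MgBr2·OEt2 (2.5 equiv), CH2=CHCH2SnBu3 (1.5 equiv), CH2Cl2, −78 → −20 °C; then H2O
Reagents that add atoms: allyltributylstannane, C=CC[Sn](CCCC)(CCCC)CCCC
Why: Keck chelation-controlled allylation: magnesium bridges the aldehyde and the α-ether oxygen, and the allyl group adds to the face of the five-membered chelate opposite the ethyl group, giving the syn (12R,13R) alcohol.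

Step 8
Reactants: 9 (4R,5R)-5-{[(4S,5R)-5-{[tert-butyl(dimethyl)silyl]oxy}-6-chlorohex-1-en-4-yl]oxy}hept-1-en-4-ol
Product: 10 (2R,3R,5Z,8S)-8-[(1R)-1-{[tert-butyl(dimethyl)silyl]oxy}-2-chloroethyl]-2-ethyl-3,4,7,8-tetrahydro-2H-oxocin-3-ol
Conditions: (H2IMes)(PCy3)Cl2Ru=CHPh (second-generation Grubbs catalyst, 5 mol %), CH2Cl2 (3 mM), 40 °C
Reagents that add atoms: none
Why: Ring-closing metathesis of the only two alkenes present closes the oxocene at C9=C10 (Z by ring size); the gauche O–C–C–O arrangements on both sides of the ether oxygen preorganise the diene for eight-membered ring closure.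

Step 9
Reactants: 10 (2R,3R,5Z,8S)-8-[(1R)-1-{[tert-butyl(dimethyl)silyl]oxy}-2-chloroethyl]-2-ethyl-3,4,7,8-tetrahydro-2H-oxocin-3-ol
Product: 11 {(1R)-1-[(2S,4Z,7S,8R)-7-bromo-8-ethyl-3,6,7,8-tetrahydro-2H-oxocin-2-yl]-2-chloroethoxy}(tert-butyl)dimethylsilane
Conditions: CBr4, (n-C8H17)3P, toluene, 70 °C
Reagents that add atoms: tetrabromomethane, BrC(Br)(Br)Br
Why: Appel bromination: the alkoxyphosphonium ion is displaced by bromide in an SN2 step, inverting C12 from R to S; these are the conditions proven on oxocenols of this family, and the silyl ether and primary chloride survive them.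

Step 10
Reactants: 11 {(1R)-1-[(2S,4Z,7S,8R)-7-bromo-8-ethyl-3,6,7,8-tetrahydro-2H-oxocin-2-yl]-2-chloroethoxy}(tert-butyl)dimethylsilane
Product: 13 (2S)-2-[(2S,4Z,7S,8R)-7-bromo-8-ethyl-3,6,7,8-tetrahydro-2H-oxocin-2-yl]oxirane, via chlorohydrin alkoxide 12 (not isolated)
Conditions: n-Bu4NF, THF, 0 → 25 °C
Reagents that add atoms: none
Why: Fluoride desilylation frees the C6 alkoxide, which displaces the neighbouring primary chloride (intramolecular Williamson reaction) to give the terminal epoxide; attack is at C5, so C6 keeps its configuration.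

Step 11
Reactants: 14 ethynyl(trimethyl)silane (2 equiv)
Product: 15 buta-1,3-diyne-1,4-diylbis(trimethylsilane)
Conditions: CuCl (5 mol %), TMEDA, O2, acetone, 25 °C
Reagents that add atoms: none
Why: Hay (Glaser-type) copper-catalysed oxidative homocoupling of the terminal alkyne gives the C1–C4 carbon chain.

Step 12
Reactants: 15 buta-1,3-diyne-1,4-diylbis(trimethylsilane)
Product: 17 buta-1,3-diyn-1-yl(trimethyl)silane, via lithium diynide 16 (not isolated)
Conditions: MeLi·LiBr (1.05 equiv), Et2O, 25 °C; then H2O, 0 °C; kept as an ether solution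
Reagents that add atoms: none
Why: Selective mono-desilylation: methyllithium attacks one silicon to give the diynide, whose negative charge protects the second silyl group; protonation gives the terminal diyne.

Step 13
Reactants: 17 buta-1,3-diyn-1-yl(trimethyl)silane
Product: 19 [(3E)-4-iodobut-3-en-1-yn-1-yl](trimethyl)silane, via alkenylzirconocene chloride 18 (not isolated)
Conditions: Cp2Zr(H)Cl, THF, 25 °C; then I2, 0 °C
Reagents that add atoms: iodine, II
Why: Hydrozirconation adds Zr–H syn across the free terminal alkyne with zirconium at the terminal carbon, and iodinolysis proceeds with retention, so the alkenyl iodide is E only.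

Step 14
Reactants: 13 (2S)-2-[(2S,4Z,7S,8R)-7-bromo-8-ethyl-3,6,7,8-tetrahydro-2H-oxocin-2-yl]oxirane; 19 [(3E)-4-iodobut-3-en-1-yn-1-yl](trimethyl)silane
Product: 22 (1S,3E)-1-[(2S,4Z,7S,8R)-7-bromo-8-ethyl-3,6,7,8-tetrahydro-2H-oxocin-2-yl]hex-3-en-5-yn-1-ol, via alkenylmagnesium chloride 20 (not isolated), via C-silylated enynol 21 (not isolated)
Conditions: 19, i-PrMgCl·LiCl, THF, −20 → 0 °C; then CuI (10 mol %), 13, −40 → −10 °C; then MeOH, K2CO3 (cat.), 25 °C; aq. work-up
Reagents that add atoms: none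
Why: Iodine–magnesium exchange keeps the E geometry, and the copper-catalysed Grignard–epoxide coupling attacks the terminal C5 to form the C4–C5 bond and release the C6 hydroxyl (S, untouched); the secondary bromide is inert at this temperature, and basic methanol removes the alkynyl silane in the same flask.

Step 15
Reactants: 22 (1S,3E)-1-[(2S,4Z,7S,8R)-7-bromo-8-ethyl-3,6,7,8-tetrahydro-2H-oxocin-2-yl]hex-3-en-5-yn-1-ol
Product: 23 (1S,3R,4S,6S,7S,9S)-4,6-dibromo-3-ethyl-9-[(2E)-pent-2-en-4-yn-1-yl]-2,8-dioxabicyclo[5.2.1]decane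
Conditions: NBS (1.1 equiv), CH2Cl2, 0 → 25 °C, dark
Reagents that add atoms: N-bromosuccinimide, O=C1CCC(=O)N1Br
Why: Transannular 5-exo bromoetherification: the C6 hydroxyl can reach C9 only from the face of the ring that carries the C7 side chain, so it opens the bromonium ion formed on the opposite face; this anti addition across the Z alkene closes the tetrahydrofuran and sets C9 (S) and C10 (S).

## Compound list

1 | (2S,2'S)-2,2'-bioxirane [(2S,3S)-1,2:3,4-diepoxybutane] | C1O[C@@H]1[C@@H]1CO1 | starting material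
2 | tert-butyl{(1R)-2-chloro-1-[(2S)-oxiran-2-yl]ethoxy}dimethylsilane | ClC[C@H](O[Si](C)(C)C(C)(C)C)[C@@H]1CO1 | intermediate
3 | (2R,3S)-2-{[tert-butyl(dimethyl)silyl]oxy}-1-chlorohex-5-en-3-ol | ClC[C@H](O[Si](C)(C)C(C)(C)C)[C@@H](O)CC=C | intermediate
4 | methyl 2-oxobutanoate | CCC(=O)C(=O)OC | starting material
5 | methyl 2-[2-(4-methylbenzenesulfonyl)hydrazinylidene]butanoate | CCC(=NNS(=O)(=O)c1ccc(C)cc1)C(=O)OC | intermediate
6 | methyl 2-diazobutanoate | CCC(=[N+]=[N-])C(=O)OC | intermediate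
7 | methyl (2R)-2-{[(4S,5R)-5-{[tert-butyl(dimethyl)silyl]oxy}-6-chlorohex-1-en-4-yl]oxy}butanoate | ClC[C@H](O[Si](C)(C)C(C)(C)C)[C@H](CC=C)O[C@H](CC)C(=O)OC | intermediate
8 | (2R)-2-{[(4S,5R)-5-{[tert-butyl(dimethyl)silyl]oxy}-6-chlorohex-1-en-4-yl]oxy}butanal | ClC[C@H](O[Si](C)(C)C(C)(C)C)[C@H](CC=C)O[C@H](CC)C=O | intermediate
9 | (4R,5R)-5-{[(4S,5R)-5-{[tert-butyl(dimethyl)silyl]oxy}-6-chlorohex-1-en-4-yl]oxy}hept-1-en-4-ol | ClC[C@H](O[Si](C)(C)C(C)(C)C)[C@H](CC=C)O[C@H](CC)[C@H](O)CC=C | intermediate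
10 | (2R,3R,5Z,8S)-8-[(1R)-1-{[tert-butyl(dimethyl)silyl]oxy}-2-chloroethyl]-2-ethyl-3,4,7,8-tetrahydro-2H-oxocin-3-ol | ClC[C@H](O[Si](C)(C)C(C)(C)C)[C@@H]1C/C=C\C[C@@H](O)[C@@H](CC)O1 | intermediate
11 | {(1R)-1-[(2S,4Z,7S,8R)-7-bromo-8-ethyl-3,6,7,8-tetrahydro-2H-oxocin-2-yl]-2-chloroethoxy}(tert-butyl)dimethylsilane | ClC[C@H](O[Si](C)(C)C(C)(C)C)[C@@H]1C/C=C\C[C@H](Br)[C@@H](CC)O1 | intermediate
12 | (1R)-1-[(2S,4Z,7S,8R)-7-bromo-8-ethyl-3,6,7,8-tetrahydro-2H-oxocin-2-yl]-2-chloroethan-1-ol, present as its tetrabutylammonium alkoxide | ClC[C@H](O)[C@@H]1C/C=C\C[C@H](Br)[C@@H](CC)O1 | intermediate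
13 | (2S)-2-[(2S,4Z,7S,8R)-7-bromo-8-ethyl-3,6,7,8-tetrahydro-2H-oxocin-2-yl]oxirane | C1O[C@@H]1[C@@H]1C/C=C\C[C@H](Br)[C@@H](CC)O1 | intermediate
14 | ethynyl(trimethyl)silane | C#C[Si](C)(C)C | starting material
15 | buta-1,3-diyne-1,4-diylbis(trimethylsilane) | C[Si](C)(C)C#CC#C[Si](C)(C)C | intermediate
16 | lithium 4-(trimethylsilyl)buta-1,3-diyn-1-ide | [Li]C#CC#C[Si](C)(C)C | intermediate
17 | buta-1,3-diyn-1-yl(trimethyl)silane | C#CC#C[Si](C)(C)C | intermediate
18 | chlorobis(cyclopentadienyl)[(1E)-4-(trimethylsilyl)but-1-en-3-yn-1-yl]zirconium | C[Si](C)(C)C#C/C=C/[Zr](Cl)(C1C=CC=C1)C1C=CC=C1 | intermediate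
19 | [(3E)-4-iodobut-3-en-1-yn-1-yl](trimethyl)silane | C[Si](C)(C)C#C/C=C/I | intermediate
20 | chloro[(1E)-4-(trimethylsilyl)but-1-en-3-yn-1-yl]magnesium (LiCl complex) | C[Si](C)(C)C#C/C=C/[Mg]Cl | intermediate
21 | (1S,3E)-1-[(2S,4Z,7S,8R)-7-bromo-8-ethyl-3,6,7,8-tetrahydro-2H-oxocin-2-yl]-6-(trimethylsilyl)hex-3-en-5-yn-1-ol, formed as its chloromagnesium alkoxide | C[Si](C)(C)C#C/C=C/C[C@H](O)[C@@H]1C/C=C\C[C@H](Br)[C@@H](CC)O1 | intermediate
22 | (1S,3E)-1-[(2S,4Z,7S,8R)-7-bromo-8-ethyl-3,6,7,8-tetrahydro-2H-oxocin-2-yl]hex-3-en-5-yn-1-ol | C#C/C=C/C[C@H](O)[C@@H]1C/C=C\C[C@H](Br)[C@@H](CC)O1 | intermediate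
23 | (1S,3R,4S,6S,7S,9S)-4,6-dibromo-3-ethyl-9-[(2E)-pent-2-en-4-yn-1-yl]-2,8-dioxabicyclo[5.2.1]decane | C#C/C=C/C[C@@H]1O[C@H]2C[C@@H]1O[C@H](CC)[C@@H](Br)C[C@@H]2Br | target

## Step count and risks

Total step count: 15.
Longest linear sequence: 10 steps (1, 2, 5, 6, 7, 8, 9, 10, 14, 15; the branch through steps 3 and 4 is equally long); the iodoenyne branch (steps 11–13) joins at step 14.

The three steps most likely to fail:

Step 5 (the proposed copper-carbene O–H insertion). The hindered alcohol may react slowly, the carbene may lose a β-hydrogen, or the diastereoselectivity at C13 may be low. The fallback uses known SN2 chemistry and sets out from 3. Commercial methyl (2S)-2-hydroxybutanoate is converted with (CF3SO2)2O and 2,6-lutidine in CH2Cl2 at −78 °C into methyl (2S)-2-{[(trifluoromethyl)sulfonyl]oxy}butanoate F1. Alcohol 3 is then alkylated with F1 in CH2Cl2 in the presence of 2,6-di-tert-butyl-4-methylpyridine at 25 °C. Displacement of the α-triflate by the neutral alcohol proceeds with clean inversion and gives the (13R) ether, so the route is rejoined at 7.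

Step 14 (copper-catalysed enynyl Grignard opening of the epoxide). The iodine–magnesium exchange on the iodoenyne may be sluggish, or the reagent may attack the C12 bromide. The fallback builds the enyne stepwise and sets out from 13. Opening with CH2=CHMgBr and CuI (10 mol %) in THF at −40 °C gives (1S)-1-[(2S,4Z,7S,8R)-7-bromo-8-ethyl-3,6,7,8-tetrahydro-2H-oxocin-2-yl]but-3-en-1-ol F2. Cross-metathesis of F2 with (E)-but-2-enal and (H2IMes)Cl2Ru=CH(2-i-PrOC6H4) (second-generation Hoveyda–Grubbs catalyst) in CH2Cl2 at 40 °C gives (2E,5S)-5-[(2S,4Z,7S,8R)-7-bromo-8-ethyl-3,6,7,8-tetrahydro-2H-oxocin-2-yl]-5-hydroxypent-2-enal F3. Colvin homologation of F3 with Me3SiCHN2 and LiN(i-Pr)2 in THF (−78 → 0 °C) turns the aldehyde into the terminal alkyne, and the route is rejoined at 22.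

Step 15 (transannular bromoetherification). The terminal enyne may interfere, or the ring ether oxygen may intercept the bromonium ion. The fallback replaces the bromonium cyclisation by alkoxymercuration and stereoretentive bromodemercuration with the alkyne kept silylated. It sets out from 21, isolated by aqueous work-up of step 14 without the methanol/K2CO3 treatment. Hg(OCOCF3)2 in MeCN at −20 °C gives, by anti 5-exo alkoxymercuration, {(1S,3R,4S,6S,7S,9S)-4-bromo-3-ethyl-9-[(2E)-5-(trimethylsilyl)pent-2-en-4-yn-1-yl]-2,8-dioxabicyclo[5.2.1]decan-6-yl}mercury trifluoroacetate F4. Aqueous KBr converts F4 into bromo{(1S,3R,4S,6S,7S,9S)-4-bromo-3-ethyl-9-[(2E)-5-(trimethylsilyl)pent-2-en-4-yn-1-yl]-2,8-dioxabicyclo[5.2.1]decan-6-yl}mercury F5. Br2 in pyridine at 0 °C in the dark cleaves the C–Hg bond with retention and gives {(3E)-5-[(1S,3R,4S,6S,7S,9S)-4,6-dibromo-3-ethyl-2,8-dioxabicyclo[5.2.1]decan-9-yl]pent-3-en-1-yn-1-yl}(trimethyl)silane F6. K2CO3 in MeOH removes the silyl group, and the route is rejoined at 23.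

Further compounds
F1 | step 5 | methyl (2S)-2-{[(trifluoromethyl)sulfonyl]oxy}butanoate | CC[C@H](OS(=O)(=O)C(F)(F)F)C(=O)OC
F2 | step 14 | (1S)-1-[(2S,4Z,7S,8R)-7-bromo-8-ethyl-3,6,7,8-tetrahydro-2H-oxocin-2-yl]but-3-en-1-ol | C=CC[C@H](O)[C@@H]1C/C=C\C[C@H](Br)[C@@H](CC)O1
F3 | step 14 | (2E,5S)-5-[(2S,4Z,7S,8R)-7-bromo-8-ethyl-3,6,7,8-tetrahydro-2H-oxocin-2-yl]-5-hydroxypent-2-enal | O=C/C=C/C[C@H](O)[C@@H]1C/C=C\C[C@H](Br)[C@@H](CC)O1
F4 | step 15 | {(1S,3R,4S,6S,7S,9S)-4-bromo-3-ethyl-9-[(2E)-5-(trimethylsilyl)pent-2-en-4-yn-1-yl]-2,8-dioxabicyclo[5.2.1]decan-6-yl}mercury trifluoroacetate | C[Si](C)(C)C#C/C=C/C[C@@H]1O[C@H]2C[C@@H]1O[C@H](CC)[C@@H](Br)C[C@@H]2[Hg]OC(=O)C(F)(F)F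
F5 | step 15 | bromo{(1S,3R,4S,6S,7S,9S)-4-bromo-3-ethyl-9-[(2E)-5-(trimethylsilyl)pent-2-en-4-yn-1-yl]-2,8-dioxabicyclo[5.2.1]decan-6-yl}mercury | C[Si](C)(C)C#C/C=C/C[C@@H]1O[C@H]2C[C@@H]1O[C@H](CC)[C@@H](Br)C[C@@H]2[Hg]Br
F6 | step 15 | {(3E)-5-[(1S,3R,4S,6S,7S,9S)-4,6-dibromo-3-ethyl-2,8-dioxabicyclo[5.2.1]decan-9-yl]pent-3-en-1-yn-1-yl}(trimethyl)silane | C[Si](C)(C)C#C/C=C/C[C@@H]1O[C@H]2C[C@@H]1O[C@H](CC)[C@@H](Br)C[C@@H]2Br
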